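**Plan**

Cuts: (a) C5–CH2 of the dihydrochalcone arm. (b) C3–C3a of the dihydrofuran ring, with the aroyl carbon put back between C3 and C3a, so that the five-membered ring O1–C2–C3–C3a–C7a becomes the six-membered pyran ring of a 2,4-diaryl-2H-chromene. (c) The C4–aryl bond of that chromene. (d) The C2–aryl bond of a flavanone.
Enabling feature: C3 bears both ring-A carbon C3a and the carbonyl carbon of the 2,4-dihydroxybenzoyl group. This aryl–CH–C(=O)–aryl unit is the retron of an oxidative 1,2-aryl shift across a 1,1-diarylalkene; here the alkene is C3=C4 of the pyran ring and the migrating aryl carbon belongs to the ring, so the shift is a ring contraction.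
Forward: chromone → (S)-flavanone → enol triflate → (S)-2,4-diaryl-2H-chromene → ring contraction by trivalent iodine (five-membered ring, aryl ketone and C3 in one operation) → C5 iodination → Heck attachment of the arm → one hydrogenolysis.
Stereochemistry: C2 comes from a ligand-controlled enantioselective conjugate arylation. C3 comes from the invertive, stereospecific shift in the 2,3-trans iodane adduct, backed by the thermodynamic trans preference.
Helpers: the three phenols present at the key step are benzyl carbonates. They deactivate ring B and the resorcinol ring, so that ring A alone migrates and alone is iodinated; they leave with the two benzyl ethers in the last step.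

Key step: step 6

Assumption: (R)-t-BuPyOx is taken to give the (S)-flavanone, by transfer of the facial sense known for this ligand class with cyclic enones. If the sense proves opposite, the (S)-ligand is used and nothing else changes.
Numbering: five-membered-ring compounds use benzofuran numbering (O1, C2, C3, C3a, C4–C7, C7a). Six-membered-ring compounds use chromene numbering (O1, C2, C3, C4, C4a, C5–C8, C8a). Ring A is the fused benzene ring and ring B is the C2 aryl group.

**Route**

Step 1
Reactants: 1 4-hydroxyphenylboronic acid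
Product: 2 4-(benzyloxycarbonyloxy)phenylboronic acid
Conditions: CbzCl, Et3N, THF, 0 °C to rt; dilute aq HCl work-up
Reagents that add atoms: benzyl chloroformate, O=C(Cl)OCc1ccccc1
Why: O-acylation of a phenol with a chloroformate; any boron mixed anhydride is hydrolysed on work-up, and the carbonate makes the future ring B electron-poor.

Step 2
Reactants: 2 4-(benzyloxycarbonyloxy)phenylboronic acid; 3 chromone
Product: 4 (2S)-2-[4-(benzyloxycarbonyloxy)phenyl]chroman-4-one
Conditions: Pd(OCOCF3)2 (cat.), (R)-t-BuPyOx (cat.), NH4PF6, H2O, ClCH2CH2Cl, 60 °C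
Reagents that add atoms: none
Why: Enantioselective conjugate addition of an arylboronic acid to a chromone under cationic divalent palladium/pyridine-oxazoline catalysis, in which the ligand fixes the face of aryl transfer and sets C2 as S, with no base present to open the flavanone or cleave the carbonate.

Step 3
Reactants: 4 (2S)-2-[4-(benzyloxycarbonyloxy)phenyl]chroman-4-one
Product: 5 (2S)-2-[4-(benzyloxycarbonyloxy)phenyl]-2H-chromen-4-yl trifluoromethanesulfonate
Conditions: Tf2O, 2,6-di-tert-butyl-4-methylpyridine, CH2Cl2, 0 °C to rt, dark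
Reagents that add atoms: trifluoromethanesulfonic anhydride, O=S(=O)(OS(=O)(=O)C(F)(F)F)C(F)(F)F
Why: Vinyl triflate formation from a ketone with Tf2O and a hindered pyridine runs by O-triflylation and loss of a C3 proton without a free enolate, so the retro-oxa-Michael opening that racemises flavanones is avoided and C2 stays S.

Step 4
Reactants: 6 4-iodoresorcinol
Product: 7 dibenzyl (4-iodo-1,3-phenylene) biscarbonate
Conditions: CbzCl (2.2 equiv), Et3N, CH2Cl2, 0 °C to rt
Reagents that add atoms: benzyl chloroformate, O=C(Cl)OCc1ccccc1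
Why: Double O-acylation of the two phenols with a chloroformate, which gives the resorcinol ring in electron-poor, hydrogenolysable form.

Step 5
Reactants: 7 dibenzyl (4-iodo-1,3-phenylene) biscarbonate; 5 (2S)-2-[4-(benzyloxycarbonyloxy)phenyl]-2H-chromen-4-yl trifluoromethanesulfonate
Product: 9 (2S)-4-[2,4-bis(benzyloxycarbonyloxy)phenyl]-2-[4-(benzyloxycarbonyloxy)phenyl]-2H-chromene, via arylzinc iodide 8 (not isolated)
Conditions: Zn dust, LiCl, THF, 25–40 °C; supernatant added to 5, Pd(OAc)2 (cat.), SPhos (cat.), THF, 25 °C, dark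
Reagents that add atoms: none
Why: LiCl-assisted zinc insertion gives an arylzinc that tolerates carbonates, and the Negishi coupling with the vinyl triflate runs base-free at room temperature, which spares the carbonates and keeps the 2H-chromene below the temperature at which reversible oxa-6π ring opening would erode C2.

Step 6
Reactants: 9 (2S)-4-[2,4-bis(benzyloxycarbonyloxy)phenyl]-2-[4-(benzyloxycarbonyloxy)phenyl]-2H-chromene
Product: 11 (2S,3S)-3-[2,4-bis(benzyloxycarbonyloxy)benzoyl]-2-[4-(benzyloxycarbonyloxy)phenyl]-2,3-dihydrobenzofuran, via hydroxy-iodane adduct 10 (not isolated)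
Conditions: PhI(OH)OTs (1.1 equiv), MeCN–CH2Cl2–H2O, 0 °C to rt, dark
Reagents that add atoms: water, O
Why: Proposed new method: the electrophilic trivalent iodine of PhI(OH)OTs should add to C3 of the C3=C4 bond on the face opposite the C2 aryl group and water should cap the doubly benzylic C4 cation to give 10, in whose diequatorial half-chair the C4–C4a bond lies antiperiplanar to the C3–iodine bond, so that C4a shifts from C4 to C3 as iodobenzene leaves and C4 is pushed out of the ring as the aryl ketone carbonyl. The closest known reaction types are the trivalent-iodine ring contraction of 4-alkyl-1,2-dihydronaphthalenes to 1-acylindanes, the oxidative 1,2-aryl shift of 1,1-diarylalkenes to alpha-aryl ketones and the contraction of flavanones to 2-aryl-2,3-dihydrobenzofuran-3-carboxylates; a 2,4-diaryl-2H-chromene has not been taken through it. The five-membered ring closes by the 1,2-shift itself: C4a bridges C3 and C4 in a phenonium-type three-centre transition state and then keeps only its bond to C3, so the six-membered pyran becomes the five-membered dihydrofuran while O1–C2 and O1–C8a stay intact. C2 is untouched, and C3 is set by inversion at the iodine-bearing carbon, which turns the 2,3-trans adduct into the 2,3-trans (2S,3S) ketone, while any cis isomer should drain to trans by acid-catalysed enolisation. The step needs migration of ring A rather than of the exocyclic C4 aryl or the C2 aryl group, attack on the alkene rather than on an arene, and no hydride loss from C2; the equatorial carbon–iodine geometry secures the first, and the three electron-withdrawing carbonates, which leave ring A with O1 as the only donor-substituted arene, secure the others.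

Step 7
Reactants: 11 (2S,3S)-3-[2,4-bis(benzyloxycarbonyloxy)benzoyl]-2-[4-(benzyloxycarbonyloxy)phenyl]-2,3-dihydrobenzofuran
Product: 12 (2S,3S)-3-[2,4-bis(benzyloxycarbonyloxy)benzoyl]-2-[4-(benzyloxycarbonyloxy)phenyl]-5-iodo-2,3-dihydrobenzofuran
Conditions: NIS, CF3CO2H (cat.), MeCN, rt, dark
Reagents that add atoms: N-iodosuccinimide, O=C1CCC(=O)N1I
Why: Acid-activated electrophilic aromatic iodination, in which ring A is the only arene with an ether donor and attack para to O1 (C5) is preferred over the ortho position C7, as is usual for 2,3-dihydrobenzofurans.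

Step 8
Reactants: 13 2,4-bis(benzyloxy)benzaldehyde
Product: 14 (±)-1-[2,4-bis(benzyloxy)phenyl]prop-2-en-1-ol
Conditions: vinylMgBr, THF, 0 °C; aq NH4Cl
Reagents that add atoms: vinylmagnesium bromide, C=C[Mg]Br
Why: 1,2-Addition of a vinyl Grignard reagent to an aldehyde; the carbinol centre is racemic and is erased in step 9.

Step 9
Reactants: 12 (2S,3S)-3-[2,4-bis(benzyloxycarbonyloxy)benzoyl]-2-[4-(benzyloxycarbonyloxy)phenyl]-5-iodo-2,3-dihydrobenzofuran; 14 (±)-1-[2,4-bis(benzyloxy)phenyl]prop-2-en-1-ol
Product: 15 (2S,3S)-5-{3-[2,4-bis(benzyloxy)phenyl]-3-oxopropyl}-3-[2,4-bis(benzyloxycarbonyloxy)benzoyl]-2-[4-(benzyloxycarbonyloxy)phenyl]-2,3-dihydrobenzofuran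
Conditions: Pd(OAc)2 (cat.), n-Bu4NCl, NaHCO3, DMF, 45 °C
Reagents that add atoms: none
Why: Heck arylation of a secondary allylic alcohol places the aryl group on the terminal carbon, and beta-hydride elimination towards the carbinol C–H gives the saturated beta-aryl ketone after tautomerisation; the aryl iodide allows mild bicarbonate conditions that should leave C3–H, the C2–O1 bond and the carbonates untouched.

Step 10
Reactants: 15 (2S,3S)-5-{3-[2,4-bis(benzyloxy)phenyl]-3-oxopropyl}-3-[2,4-bis(benzyloxycarbonyloxy)benzoyl]-2-[4-(benzyloxycarbonyloxy)phenyl]-2,3-dihydrobenzofuran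
Product: 16 CNP0136359.1, (2S,3S)-3-(2,4-dihydroxybenzoyl)-5-[3-(2,4-dihydroxyphenyl)-3-oxopropyl]-2-(4-hydroxyphenyl)-2,3-dihydrobenzofuran
Conditions: H2 (1 atm), 10% Pd/C, EtOAc, rt, stopped at the end of uptake
Reagents that add atoms: none
Why: Catalytic hydrogenolysis cleaves the two benzyl ethers and the three benzyl carbonates (the latter with loss of CO2) under neutral conditions, so no base meets the epimerisable C3–H or the p-hydroxybenzylic C2–O1 bond, and the hydrogen-bonded 2-hydroxyaryl ketones resist reduction.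

**Compound list**

1 | 4-hydroxyphenylboronic acid | OB(O)c1ccc(O)cc1 | starting material
2 | 4-(benzyloxycarbonyloxy)phenylboronic acid | OB(O)c1ccc(OC(=O)OCc2ccccc2)cc1 | intermediate
3 | chromone (4H-chromen-4-one) | O=c1ccoc2ccccc12 | starting material
4 | (2S)-2-[4-(benzyloxycarbonyloxy)phenyl]chroman-4-one | O=C1C[C@@H](c2ccc(OC(=O)OCc3ccccc3)cc2)Oc2ccccc12 | intermediate
5 | (2S)-2-[4-(benzyloxycarbonyloxy)phenyl]-2H-chromen-4-yl trifluoromethanesulfonate | O=S(=O)(OC1=C[C@@H](c2ccc(OC(=O)OCc3ccccc3)cc2)Oc2ccccc12)C(F)(F)F | intermediate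
6 | 4-iodoresorcinol (4-iodobenzene-1,3-diol) | Oc1ccc(I)c(O)c1 | starting material
7 | dibenzyl (4-iodo-1,3-phenylene) biscarbonate | Ic1ccc(OC(=O)OCc2ccccc2)cc1OC(=O)OCc1ccccc1 | intermediate
8 | [2,4-bis(benzyloxycarbonyloxy)phenyl]zinc iodide (LiCl-solvated, not isolated) | I[Zn]c1ccc(OC(=O)OCc2ccccc2)cc1OC(=O)OCc1ccccc1 | intermediate
9 | (2S)-4-[2,4-bis(benzyloxycarbonyloxy)phenyl]-2-[4-(benzyloxycarbonyloxy)phenyl]-2H-chromene | C1(c2ccc(OC(=O)OCc3ccccc3)cc2OC(=O)OCc2ccccc2)=C[C@@H](c2ccc(OC(=O)OCc3ccccc3)cc2)Oc2ccccc12 | intermediate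
10 | hydroxy-iodane adduct (not isolated): 4-[2,4-bis(benzyloxycarbonyloxy)phenyl]-2-[4-(benzyloxycarbonyloxy)phenyl]-3-[phenyl(tosyloxy)-λ3-iodanyl]chroman-4-ol, C2 in space as in 9, iodanyl group trans to the C2 aryl group, hydroxyl trans to the iodanyl group | O[C@@]1(c2ccc(OC(=O)OCc3ccccc3)cc2OC(=O)OCc2ccccc2)[C@H](I(c2ccccc2)OS(=O)(=O)c2ccc(C)cc2)[C@@H](c2ccc(OC(=O)OCc3ccccc3)cc2)Oc2ccccc21 | intermediate
11 | (2S,3S)-3-[2,4-bis(benzyloxycarbonyloxy)benzoyl]-2-[4-(benzyloxycarbonyloxy)phenyl]-2,3-dihydrobenzofuran (2,3-trans) | c1ccc2c(c1)[C@H](C(=O)c1ccc(OC(=O)OCc3ccccc3)cc1OC(=O)OCc1ccccc1)[C@@H](c1ccc(OC(=O)OCc3ccccc3)cc1)O2 | intermediate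
12 | (2S,3S)-3-[2,4-bis(benzyloxycarbonyloxy)benzoyl]-2-[4-(benzyloxycarbonyloxy)phenyl]-5-iodo-2,3-dihydrobenzofuran | Ic1ccc2c(c1)[C@H](C(=O)c1ccc(OC(=O)OCc3ccccc3)cc1OC(=O)OCc1ccccc1)[C@@H](c1ccc(OC(=O)OCc3ccccc3)cc1)O2 | intermediate
13 | 2,4-bis(benzyloxy)benzaldehyde | O=Cc1ccc(OCc2ccccc2)cc1OCc1ccccc1 | starting material
14 | (±)-1-[2,4-bis(benzyloxy)phenyl]prop-2-en-1-ol | C=CC(O)c1ccc(OCc2ccccc2)cc1OCc1ccccc1 | intermediate
15 | (2S,3S)-5-{3-[2,4-bis(benzyloxy)phenyl]-3-oxopropyl}-3-[2,4-bis(benzyloxycarbonyloxy)benzoyl]-2-[4-(benzyloxycarbonyloxy)phenyl]-2,3-dihydrobenzofuran | O=C(CCc1ccc2c(c1)[C@H](C(=O)c1ccc(OC(=O)OCc3ccccc3)cc1OC(=O)OCc1ccccc1)[C@@H](c1ccc(OC(=O)OCc3ccccc3)cc1)O2)c1ccc(OCc2ccccc2)cc1OCc1ccccc1 | intermediate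
16 | CNP0136359.1, (2S,3S)-3-(2,4-dihydroxybenzoyl)-5-[3-(2,4-dihydroxyphenyl)-3-oxopropyl]-2-(4-hydroxyphenyl)-2,3-dihydrobenzofuran | O=C(CCc1ccc2c(c1)[C@H](C(=O)c1ccc(O)cc1O)[C@@H](c1ccc(O)cc1)O2)c1ccc(O)cc1O | target

**Summary**

Total step count: 10.
Longest linear sequence: 8 steps (1, 2, 3, 5, 6, 7, 9, 10).

**Steps most likely to fail**

Step 6. Several processes may compete with the wanted shift:
- migration of the exocyclic C4 aryl group or of the C2 aryl group instead of ring A;
- closure of the C4 oxygen onto C3;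
- capture of the C4 cation by the neighbouring ortho carbonate;
- hydride loss from C2 with aromatisation of the pyran ring.

The fallback sets out from 9 and takes the oxidative shift apart into three known operations. Dihydroxylation of the C3=C4 bond with OsO4 (cat.) and NMO, from the face opposite the C2 aryl group, should give the 3,4-cis-diol F1. MsCl and Et3N in CH2Cl2 at 0 °C should sulfonylate only the secondary C3 hydroxyl to give the C3 monomesylate F2. Et3Al in CH2Cl2 at −78 °C (semipinacol rearrangement of a 2-sulfonyloxy tertiary alcohol) should then move C4a from C4 to C3 with inversion. The equatorial leaving group is again antiperiplanar to the C4–C4a bond. No oxidant meets the arenes or C2–H, and the C4 hydroxyl is cis to the leaving group, so it cannot displace it. The fallback comes back to the route at 11.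

Step 5. The risks are slow zinc insertion, acyl transfer from the ortho carbonate to the metalated carbon, and erosion of C2 by electrocyclic ring opening if the coupling needs heat. The fallback sets out from 7 and moves all heating onto the achiral partner. Miyaura borylation (PdCl2(dppf), B2pin2, KOAc, dioxane, 80 °C) should give the isolable aryl pinacol boronate F3. This is joined to 5 by Suzuki coupling (Pd(OAc)2, SPhos, CsF, THF, 25–35 °C, dark). The fallback comes back to the route at 9.

Step 9. The risks are beta-hydride elimination away from the carbinol carbon, ionisation of the electron-rich allylic alcohol, and base-induced loss of carbonate groups during a slow reaction. The fallback sets out from 14. MnO2 in CH2Cl2 should oxidise it to the aryl vinyl ketone F4, which is used at once. Heck reaction of F4 with 12 (Pd(OAc)2, n-Bu4NCl, NaHCO3, DMF, 45 °C) has only one direction of beta-hydride elimination and should give the protected (E)-chalcone F5. The conditions of step 10 then saturate the enone C=C bond while removing all five benzyl-type groups. The fallback comes back to the route at 16.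

**Further compounds**

F1 | step 6 | 4-[2,4-bis(benzyloxycarbonyloxy)phenyl]-2-[4-(benzyloxycarbonyloxy)phenyl]chroman-3,4-diol, 3,4-cis, both hydroxyls trans to the C2 aryl group, C2 in space as in 9 | O[C@]1(c2ccc(OC(=O)OCc3ccccc3)cc2OC(=O)OCc2ccccc2)[C@H](O)[C@@H](c2ccc(OC(=O)OCc3ccccc3)cc2)Oc2ccccc21
F2 | step 6 | C3 methanesulfonate of F1 (tertiary C4 hydroxyl free) | O[C@]1(c2ccc(OC(=O)OCc3ccccc3)cc2OC(=O)OCc2ccccc2)[C@H](OS(C)(=O)=O)[C@@H](c2ccc(OC(=O)OCc3ccccc3)cc2)Oc2ccccc21
F3 | step 5 | 2-[2,4-bis(benzyloxycarbonyloxy)phenyl]-4,4,5,5-tetramethyl-1,3,2-dioxaborolane | CC1(C)OB(OC1(C)C)c1ccc(OC(=O)OCc2ccccc2)cc1OC(=O)OCc1ccccc1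
F4 | step 9 | 1-[2,4-bis(benzyloxy)phenyl]prop-2-en-1-one | C=CC(=O)c1ccc(OCc2ccccc2)cc1OCc1ccccc1
F5 | step 9 | (2S,3S)-5-{(E)-3-[2,4-bis(benzyloxy)phenyl]-3-oxoprop-1-enyl}-3-[2,4-bis(benzyloxycarbonyloxy)benzoyl]-2-[4-(benzyloxycarbonyloxy)phenyl]-2,3-dihydrobenzofuran | O=C(/C=C/c1ccc2c(c1)[C@H](C(=O)c1ccc(OC(=O)OCc3ccccc3)cc1OC(=O)OCc1ccccc1)[C@@H](c1ccc(OC(=O)OCc3ccccc3)cc1)O2)c1ccc(OCc2ccccc2)cc1OCc1ccccc1
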